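Next to this flask stands a neighbour with 0.0050 M of Z at the same loading of E, and one reckoning has to serve both.

Z 0.020 M (fed, over 50 min); E 0.01 mol%; Q 0.35 µM; time 25 h; the fed solution adds 0.10 times the starting volume

    Z + E → X + E, rate k1*[Z]*[E]/(1 + ([Z]/Km1) + ([Z]/Ksi1)^2) (Km1 = 21.3 mM, Ksi1 = 12.2 mM, k1 = 1.68 × 10⁵ L mol⁻¹ min⁻¹)
    E + Q → E.Q (k2 = 85800 L mol⁻¹ s⁻¹)
    X + E ⇌ D + E, rate k3*[E]*[X] forward; the back reaction follows from the equilibrium constant (K3 = 1.2, k3 = 21400 L mol⁻¹ min⁻¹)
    E → L (k4 = 0.0433 min⁻¹)

- the X standing at 25 h, as a percentage of the Z charged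
- the D standing at 25 h, as a percentage of the Z charged
- amount of X if the flask were left three thousand times as long, in percent of the Z charged

Q meets 2.00 µM of E and binds it within about 5.83 s, far faster than E decays. So 1.65 µM of E stays at work, with a lifetime of 23.1 min.

Steps 1 and 4 both carry [E], so dividing one rate by the other removes time. What remains is one ratio:

R = 1.68 × 10⁵ L mol⁻¹ min⁻¹ × 1.65 µM / 0.0433 min⁻¹ = 6.40

R is the reach, the number of e-foldings of Z that the working E can perform before it dies.

The denominator f of the rate law shortens this. At a trial Z of 5.00 mM, with the feed's volume set aside, f = 1.40, and Z behaves as pseudo-first-order.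

Way one puts the whole charge in at the start:

Z left = exp(−R/f) = 1.03%

Way two follows portions of the dose. A portion meets the E still alive on arrival, and keeps exp(−Rφ/f), where φ is the living share of E:

first portion 1.04%, middle 21.3%, last 59.2%

Z left, weights 1, 4, 1: 24.3%

The two part, and way one cheats. The dose lasts 50 min, longer than the life of E, so the last portion meets 11.5% of the working E. Way two also returns about its trial Z, so it stands.

Step 3 has a reach too, and X born in mid-dose sees 0.276 of it. Relaxing towards 1.2, that turns 21.7% of the product into D. This reckoning therefore gives X 59.3% and D 16.4%. The run lasts 65.0 lifetimes of E, so the late X equals the X at 25 h.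

The forecast, a little apart from this reckoning, gives X 57.5%, D 14.5% and late X 57.5%, on the ground that “catalysis stops after a few hours”.

The simulated flask gives X 58.3%, D 13.7% and late X 58.3%, with Z left at 28% against the reckoned 24.3%.

This flask is at rest by 25 h. The reach still unspent there is R·exp(−k4·t) = 3.97 × 10⁻²⁸, and E stands at 0% of its charge, with L at 82.5% and E.Q at 17.5%. Ten times the time changes nothing: Z stays at 28.1%, X at 58.3% and D at 13.7%. This rest is not equilibrium, since D over X reads 0.235 against 1.2.

In the neighbour, 0.500 µM of E faces the same 0.35 µM of Q, so R falls from 6.40 to 0.582. With f = 1.30 at a trial Z of 4.00 mM, the portions leave 83.8% of its Z. The simulated neighbour holds 84%.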